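**Retrosynthetic overview**
1. Vibsanin E ⇐ enol esterification of keto-aldehyde 17 ⇐ ozonolysis of allyl diketone 15 ⇐ acetyl-radical hydroacylation of exo-methylene ketone 13 ⇐ α-methylenation of allyl ketone 12.
2. 12 ⇐ key step: one-carbon radical ring expansion of siloxycyclopropane 10 with allyl capture (bicyclo[3.3.1]nonanone → bicyclo[4.3.1]decanone; the inserted carbon comes from CH2I2).
3. 10 ⇐ tricyclic ketone 8 ⇐ Lewis-acid cation–olefin/oxa-cyclisation of Baylis–Hillman alcohol 7 (cyclohexane and tetrahydropyran rings closed together).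
4. 7 ⇐ enone 5 ⇐ ketone 4 ⇐ Cu-catalysed asymmetric conjugate addition to 3-methylcyclohexenone (sets the quaternary centre; every other centre is relayed from it).
5. Ring order: cyclohexanone (bought) → cyclohexane + pyran (step 4) → cycloheptanone (step 6).

Assumption: locants of tricyclic compounds are those of the von Baeyer names in the compound list, "exo" is the face of the carbocycle syn to the 1-methyl group (anti to the CH2CH2 bridge), and the SMILES define absolute configuration.

**Step 1**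
Reactants: 1 3-methylcyclohex-2-en-1-one; 2 5-bromo-2-methylpent-2-ene
Product: 4 (R)-3-methyl-3-(4-methylpent-3-en-1-yl)cyclohexan-1-one, via Grignard reagent 3 (not isolated)
Conditions: Mg, Et2O; then 1, Cu(OTf)2 (3 mol %), chiral C2-symmetric imidazolinium NHC precursor (4 mol %, enantiomer giving R), Et2O, 0 °C; aq NH4Cl
Reagents that add atoms: none
Why: Cu–NHC-catalysed asymmetric conjugate addition of a Grignard reagent to a β-methyl enone creates the quaternary stereocentre under catalyst control (ee about 90%, upgraded if needed by recrystallising 8).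

**Step 2**
Reactants: 4 (R)-3-methyl-3-(4-methylpent-3-en-1-yl)cyclohexan-1-one
Product: 5 (S)-5-methyl-5-(4-methylpent-3-en-1-yl)cyclohex-2-en-1-one
Conditions: IBX (2 equiv), DMSO–fluorobenzene, 70 °C
Reagents that add atoms: none
Why: IBX ketone dehydrogenation can only place the double bond on the side away from the quaternary carbon, so a single enone forms and the stereocentre is untouched (descriptor changes by CIP priority only).

**Step 3**
Reactants: 5 (S)-5-methyl-5-(4-methylpent-3-en-1-yl)cyclohex-2-en-1-one; 6 formaldehyde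
Product: 7 (S)-2-(hydroxymethyl)-5-methyl-5-(4-methylpent-3-en-1-yl)cyclohex-2-en-1-one
Conditions: 37% aq HCHO, DMAP (20 mol %), THF–H2O, rt
Reagents that add atoms: none
Why: Morita–Baylis–Hillman hydroxymethylation of a cyclohexenone with an unhindered β-CH installs the future pyran CH2O carbon at the α-position.

**Step 4**
Reactants: 7 (S)-2-(hydroxymethyl)-5-methyl-5-(4-methylpent-3-en-1-yl)cyclohex-2-en-1-one
Product: 8 1,7,7-trimethyl-6-oxatricyclo[6.2.2.0(4,9)]dodecan-3-one
Conditions: BF3·OEt2 (1.2 equiv), CH2Cl2, −78 → 0 °C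
Reagents that add atoms: none
Why: Lewis-acid cation–olefin (Prins-type conjugate) cyclisation of the axial homoprenyl chain onto the enone β-carbon closes the cyclohexane through a chair transition state, the tertiary cation is trapped by the CH2OH oxygen, and the 1,3-diaxial bridge plus the cis-fused pyran fix C4, C8 and C9 relative to C1.

**Step 5**
Reactants: 8 1,7,7-trimethyl-6-oxatricyclo[6.2.2.0(4,9)]dodecan-3-one
Product: 10 exo-2,3-methano-1,7,7-trimethyl-3-(trimethylsilyloxy)-6-oxatricyclo[6.2.2.0(4,9)]dodecane, via TMS enol ether 9 (not isolated)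
Conditions: LDA, TMSCl, THF, −78 °C (internal quench); volatiles off, crude 9 in CH2Cl2; Et2Zn, CH2I2, 0 °C → rt
Reagents that add atoms: chlorotrimethylsilane C[Si](C)(C)Cl; diiodomethane ICI
Why: Kinetic deprotonation takes the C2 methylene in preference to the C4 ring-fusion methine, and Simmons–Smith (Furukawa) cyclopropanation of the enol silane from the exo face delivers the carbon that will be inserted (the two new centres are erased in step 6).

**Step 6**
Reactants: 10 exo-2,3-methano-1,7,7-trimethyl-3-(trimethylsilyloxy)-6-oxatricyclo[6.2.2.0(4,9)]dodecane; 11 allyl methyl sulfone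
Product: 12 11-exo-allyl-1,5,5-trimethyl-6-oxatricyclo[6.3.2.0(4,13)]tridecan-9-one
Conditions: 9-mesityl-10-methylacridinium BF4 (5 mol %), 11 (3 equiv), MeCN, 450 nm LEDs, rt, degassed; aqueous work-up
Reagents that add atoms: none
Why: Proposed new method: photo-oxidation of the siloxycyclopropane gives a radical cation whose endocyclic C–C bond undergoes β-scission (strain relief, more stable secondary radical), which expands the ring to the cycloheptanone; the ring-expanded β-keto radical is then allylated by the sulfone (SH2′) on the exo face, which sets C11, while the expelled MeSO2 radical is reduced by the acridine radical (redox-neutral) and the sulfinate takes up Me3Si. The closest known reaction types are the FeCl3 (Saegusa) ring expansion of 1-siloxybicyclo[n.1.0]alkanes and photoredox ring-opening allylation of cycloalkanols with allyl sulfones.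

**Step 7**
Reactants: 12 11-exo-allyl-1,5,5-trimethyl-6-oxatricyclo[6.3.2.0(4,13)]tridecan-9-one; 6 formaldehyde (as paraformaldehyde)
Product: 13 11-exo-allyl-1,5,5-trimethyl-10-methylidene-6-oxatricyclo[6.3.2.0(4,13)]tridecan-9-one
Conditions: (CH2O)n, N-methylanilinium trifluoroacetate, THF, reflux, short reaction time
Reagents that add atoms: none
Why: Mannich-type (Gras) α-methylenation can eliminate only at the C10 methylene, since the other α-carbon (C8) is a methine, giving the exocyclic enone.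

**Step 8**
Reactants: 13 11-exo-allyl-1,5,5-trimethyl-10-methylidene-6-oxatricyclo[6.3.2.0(4,13)]tridecan-9-one; 14 acetaldehyde
Product: 15 11-exo-allyl-1,5,5-trimethyl-10-endo-(2-oxopropyl)-6-oxatricyclo[6.3.2.0(4,13)]tridecan-9-one
Conditions: (n-Bu4N)4W10O32 (2 mol %), 14 (5 equiv), MeCN, 390 nm LEDs, rt, degassed
Reagents that add atoms: none
Why: Decatungstate-photocatalysed hydroacylation (acyl-radical Giese addition) puts the acetyl group on the exocyclic CH2, and back hydrogen-atom transfer to the planar C10 α-keto radical from the open exo face leaves H exo and the 2-oxopropyl group endo, trans to the allyl group (C–C bond formation at C10 by enolate alkylation would be expected to give the epimer).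

**Step 9**
Reactants: 15 11-exo-allyl-1,5,5-trimethyl-10-endo-(2-oxopropyl)-6-oxatricyclo[6.3.2.0(4,13)]tridecan-9-one
Product: 17 2-[1,5,5-trimethyl-9-oxo-10-(2-oxopropyl)-6-oxatricyclo[6.3.2.0(4,13)]tridecan-11-yl]acetaldehyde, via secondary ozonide 16 (not isolated)
Conditions: O3, CH2Cl2, −78 °C (Sudan III end point); then Me2S, −78 °C → rt
Reagents that add atoms: ozone [O-][O+]=O
Why: Ozonolysis with reductive work-up cleaves the only C=C bond (the allyl group) to the two-carbon aldehyde without touching the ketones or stereocentres.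

**Step 10**
Reactants: 17 2-[1,5,5-trimethyl-9-oxo-10-(2-oxopropyl)-6-oxatricyclo[6.3.2.0(4,13)]tridecan-11-yl]acetaldehyde; 18 3-methylbut-2-enoic acid
Product: 20 vibsanin E, via anhydride 19 (not isolated)
Conditions: 18 (2.2 equiv), DCC (1.1 equiv), CH2Cl2, 0 °C → rt, filter; then 17, DMAP, Et3N, CH2Cl2, rt; chromatographic removal of the Z isomer
Reagents that add atoms: none
Why: DMAP-catalysed enol esterification (O-acylation of the aldehyde enol) is much faster for the aldehyde than for the two hindered ketones, the mild amine base leaves C10 untouched, and the E enol ester is the thermodynamically favoured isomer.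

**Compound list**
1 | 3-methylcyclohex-2-en-1-one | CC1=CC(=O)CCC1 | starting material
2 | 5-bromo-2-methylpent-2-ene | CC(C)=CCCBr | starting material
3 | (4-methylpent-3-en-1-yl)magnesium bromide | CC(C)=CCC[Mg]Br | intermediate
4 | (R)-3-methyl-3-(4-methylpent-3-en-1-yl)cyclohexan-1-one | CC(C)=CCC[C@@]1(C)CCCC(=O)C1 | intermediate
5 | (S)-5-methyl-5-(4-methylpent-3-en-1-yl)cyclohex-2-en-1-one | CC(C)=CCC[C@@]1(C)CC=CC(=O)C1 | intermediate
6 | formaldehyde | C=O | starting material
7 | (S)-2-(hydroxymethyl)-5-methyl-5-(4-methylpent-3-en-1-yl)cyclohex-2-en-1-one | CC(C)=CCC[C@@]1(C)CC=C(CO)C(=O)C1 | intermediate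
8 | 1,7,7-trimethyl-6-oxatricyclo[6.2.2.0(4,9)]dodecan-3-one (bicyclo[3.3.1]nonan-3-one with cis-fused 2,2-dimethyltetrahydropyran; H-4, H-8, H-9 mutually cis) | O=C1[C@@H]2COC(C)(C)[C@@H]3CC[C@@](C)(C[C@@H]32)C1 | intermediate
9 | 1,7,7-trimethyl-3-(trimethylsilyloxy)-6-oxatricyclo[6.2.2.0(4,9)]dodec-2-ene | C[Si](C)(C)OC=1[C@@H]2COC(C)(C)[C@@H]3CC[C@@](C)(C[C@@H]32)C=1 | intermediate
10 | exo-2,3-methano-1,7,7-trimethyl-3-(trimethylsilyloxy)-6-oxatricyclo[6.2.2.0(4,9)]dodecane (cyclopropane CH2 exo, OSiMe3 and H-2 endo) | C[Si](C)(C)O[C@]1(C2)[C@@H]3COC(C)(C)[C@@H]4CC[C@@](C)(C[C@@H]43)[C@H]12 | intermediate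
11 | allyl methyl sulfone (3-(methylsulfonyl)prop-1-ene) | C=CCS(C)(=O)=O | starting material
12 | 11-exo-allyl-1,5,5-trimethyl-6-oxatricyclo[6.3.2.0(4,13)]tridecan-9-one (allyl syn to 1-CH3; H-4, H-8, H-13 mutually cis) | C1C(=O)[C@@H]2COC(C)(C)[C@@H]3CC[C@@](C)(C[C@@H]32)[C@H]1CC=C | intermediate
13 | 11-exo-allyl-1,5,5-trimethyl-10-methylidene-6-oxatricyclo[6.3.2.0(4,13)]tridecan-9-one | C=C1C(=O)[C@@H]2COC(C)(C)[C@@H]3CC[C@@](C)(C[C@@H]32)[C@H]1CC=C | intermediate
14 | acetaldehyde | CC=O | starting material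
15 | 11-exo-allyl-1,5,5-trimethyl-10-endo-(2-oxopropyl)-6-oxatricyclo[6.3.2.0(4,13)]tridecan-9-one (10,11-trans) | CC(=O)C[C@@H]1C(=O)[C@@H]2COC(C)(C)[C@@H]3CC[C@@](C)(C[C@@H]32)[C@H]1CC=C | intermediate
16 | secondary ozonide of 15 (3-substituted 1,2,4-trioxolane, ozonide carbon unassigned) | CC(=O)C[C@@H]1C(=O)[C@@H]2COC(C)(C)[C@@H]3CC[C@@](C)(C[C@@H]32)[C@H]1CC4OCOO4 | intermediate
17 | 2-[1,5,5-trimethyl-9-oxo-10-(2-oxopropyl)-6-oxatricyclo[6.3.2.0(4,13)]tridecan-11-yl]acetaldehyde | CC(=O)C[C@@H]1C(=O)[C@@H]2COC(C)(C)[C@@H]3CC[C@@](C)(C[C@@H]32)[C@H]1CC=O | intermediate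
18 | 3-methylbut-2-enoic acid | CC(C)=CC(=O)O | starting material
19 | 3-methylbut-2-enoic anhydride | CC(C)=CC(=O)OC(=O)C=C(C)C | intermediate
20 | vibsanin E, (E)-2-[1,5,5-trimethyl-9-oxo-10-(2-oxopropyl)-6-oxatricyclo[6.3.2.0(4,13)]tridecan-11-yl]ethenyl 3-methylbut-2-enoate | CC(=O)C[C@@H]1C(=O)[C@@H]2COC(C)(C)[C@@H]3CC[C@@](C)(C[C@@H]32)[C@H]1/C=C/OC(=O)C=C(C)C | target

**Step count and risks**

Total step count: 10. Longest linear sequence: 10.

Steps most likely to fail:

Step 6 (the proposed ring expansion/allylation). The unactivated allyl sulfone may trap the secondary radical too slowly, or the exocyclic cyclopropane bond may cleave instead. The fallback uses known chemistry and sets out from 10. FeCl3 in DMF at 0 °C (Saegusa oxidation) opens the cyclopropane to the ring-expanded 11-chloro-1,5,5-trimethyl-6-oxatricyclo[6.3.2.0(4,13)]tridecan-9-one F1. NaOAc in refluxing MeOH eliminates HCl to the enone 1,5,5-trimethyl-6-oxatricyclo[6.3.2.0(4,13)]tridec-10-en-9-one F2. Hosomi–Sakurai addition (allyltrimethylsilane, TiCl4, CH2Cl2, −78 °C) then delivers the allyl group to the exo face of C11, and the route is rejoined at 12.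

Step 8 (hydroacylation and the C10 configuration). Hydrogen abstraction at ether or allylic C–H bonds may compete, and the facial preference of H delivery at C10 is predicted rather than demonstrated. The fallback sets out from 13. Polar 1,4-addition of 2-lithio-2-methyl-1,3-dithiane (THF–HMPA, −78 °C) with low-temperature protonation of the enolate by AcOH gives the dithiane adduct 11-exo-allyl-1,5,5-trimethyl-10-[(2-methyl-1,3-dithian-2-yl)methyl]-6-oxatricyclo[6.3.2.0(4,13)]tridecan-9-one F3. Dethioacetalisation (MeI, CaCO3, aq MeCN) rejoins the route at 15.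

Step 10 (enol ester). The base-sensitive keto-aldehyde can undergo aldol side reactions, and the E/Z ratio may be poor. The fallback sets out from 15 and avoids the aldehyde. Ru–H isomerisation (RuHCl(CO)(PPh3)3, toluene, 80 °C) gives the (E)-prop-1-enyl compound 1,5,5-trimethyl-10-(2-oxopropyl)-11-[(E)-prop-1-enyl]-6-oxatricyclo[6.3.2.0(4,13)]tridecan-9-one F4. Cross-metathesis with vinylboronic acid pinacol ester (Hoveyda–Grubbs II) gives the (E)-alkenyl boronate 1,5,5-trimethyl-10-(2-oxopropyl)-11-[(E)-2-(pinacolboryl)ethenyl]-6-oxatricyclo[6.3.2.0(4,13)]tridecan-9-one F5. KHF2 converts it to the potassium (E)-alkenyltrifluoroborate F6. Stereoretentive Cu-catalysed C–O coupling with acid 18 (Cu(OAc)2, DMAP, 4 Å MS, O2, CH2Cl2) returns to the route at 20 with the E geometry fixed.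

**Further compounds**
F1 | step 6 | 11-chloro-1,5,5-trimethyl-6-oxatricyclo[6.3.2.0(4,13)]tridecan-9-one | C1C(=O)[C@@H]2COC(C)(C)[C@@H]3CC[C@@](C)(C[C@@H]32)C1Cl
F2 | step 6 | 1,5,5-trimethyl-6-oxatricyclo[6.3.2.0(4,13)]tridec-10-en-9-one | O=C1[C@@H]2COC(C)(C)[C@@H]3CC[C@@](C)(C[C@@H]32)C=C1
F3 | step 8 | 11-exo-allyl-1,5,5-trimethyl-10-[(2-methyl-1,3-dithian-2-yl)methyl]-6-oxatricyclo[6.3.2.0(4,13)]tridecan-9-one | CC1(C[C@@H]2C(=O)[C@@H]3COC(C)(C)[C@@H]4CC[C@@](C)(C[C@@H]43)[C@H]2CC=C)SCCCS1
F4 | step 10 | 1,5,5-trimethyl-10-(2-oxopropyl)-11-[(E)-prop-1-enyl]-6-oxatricyclo[6.3.2.0(4,13)]tridecan-9-one | CC(=O)C[C@@H]1C(=O)[C@@H]2COC(C)(C)[C@@H]3CC[C@@](C)(C[C@@H]32)[C@H]1/C=C/C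
F5 | step 10 | 1,5,5-trimethyl-10-(2-oxopropyl)-11-[(E)-2-(4,4,5,5-tetramethyl-1,3,2-dioxaborolan-2-yl)ethenyl]-6-oxatricyclo[6.3.2.0(4,13)]tridecan-9-one | CC(=O)C[C@@H]1C(=O)[C@@H]2COC(C)(C)[C@@H]3CC[C@@](C)(C[C@@H]32)[C@H]1/C=C/B4OC(C)(C)C(C)(C)O4
F6 | step 10 | potassium (E)-trifluoro{2-[1,5,5-trimethyl-9-oxo-10-(2-oxopropyl)-6-oxatricyclo[6.3.2.0(4,13)]tridecan-11-yl]ethenyl}borate | CC(=O)C[C@@H]1C(=O)[C@@H]2COC(C)(C)[C@@H]3CC[C@@](C)(C[C@@H]32)[C@H]1/C=C/[B-](F)(F)F.[K+]
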